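**Strategy**

The flavanone is disconnected at the O1–C8a aryl ether bond. In ring C, O1 joins the C2 stereocentre to C8a of ring A, so O1 can be carried as the hydroxyl of an (S)-benzylic alcohol set by asymmetric transfer hydrogenation, and closed onto a C8a bromide by palladium-catalysed O-arylation without touching the C2–O bond. The precursor is an open 1,3-diarylpropane: (S)-carbinol at future C2, a triisopropylsilyl-protected carbinol at future C4, bromine at future C8a, and the geranyl group already fixed between two MOM-protected oxygens of ring A. One operation forms ring C; desilylation, oxidation and MOM removal then give the target.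

Key step: step 9

**Remarks before the steps**

- Flavanone numbering is used: ring A is the bromo/geranyl ring, ring B the 3-oxy-4-methoxyphenyl ring, ring C the oxygen heterocycle. Geranyl = (2E)-3,7-dimethylocta-2,6-dien-1-yl; MOM = methoxymethyl; TIPS = triisopropylsilyl; TES = triethylsilyl.
- Assumption: the carbinol carbon next to ring A (chain C3 of 12–14, flavan C4 of 15 and 16) is formed without control. Both epimers are carried together because step 11 destroys this centre, so it has no descriptor in names and SMILES.
- Assumption: 1-(3-hydroxy-4-methoxyphenyl)ethanone (9) is bought.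
- Design notes:
  - Geranyl enters through an aryl iodide, because an alkyllithium would exchange the bromine and a lithium amide would metalate next to it.
  - The C2 carbinol is made last by ketone reduction, so its oxygen never carries a group that must be removed oxidatively beside electron-rich benzylic ethers.
  - The C4 oxygen carries TIPS, because a smaller silyl group could shift to the neighbouring alkoxide under the basic coupling conditions.

**Route**

Step 1
Reactants: 1 5-bromoresorcinol
Product: 2 5-bromo-2-iodobenzene-1,3-diol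
Conditions: I2, NaHCO3, H2O–THF, 0 °C to rt
Reagents that add atoms: iodine, II
Why: Electrophilic aromatic iodination of the resorcinol monoanion in aqueous hydrogencarbonate should occur at C2 between the two oxygens, as it does for resorcinol itself, the alternative positions being shielded by the neighbouring bromine.

Step 2
Reactants: 2 5-bromo-2-iodobenzene-1,3-diol
Product: 3 5-bromo-2-iodo-1,3-bis(methoxymethoxy)benzene
Conditions: MOMCl, iPr2NEt, CH2Cl2, 0 °C to rt
Reagents that add atoms: chloromethyl methyl ether, COCCl
Why: Standard O-alkylation of phenols gives the bis-MOM ether, whose acetals tolerate the organometallic, basic, reductive and oxidative steps that follow.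

Step 3
Reactants: 3 5-bromo-2-iodo-1,3-bis(methoxymethoxy)benzene; 4 geranyl bromide
Product: 6 5-bromo-2-geranyl-1,3-bis(methoxymethoxy)benzene, via arylmagnesium chloride 5 (not isolated)
Conditions: iPrMgCl·LiCl, THF, −20 to 0 °C; then CuBr·SMe2 (10 mol%), 4, −20 °C to rt
Reagents that add atoms: none
Why: Iodine–magnesium exchange is far faster at the doubly chelated C–I bond than at C–Br, and copper-catalysed allylic substitution at the primary carbon of geranyl bromide (SN2, no transposition) leaves the E double bond untouched.

Step 4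
Reactants: 6 5-bromo-2-geranyl-1,3-bis(methoxymethoxy)benzene
Product: 8 2-bromo-5-geranyl-4,6-bis(methoxymethoxy)benzaldehyde, via aryllithium 7 (not isolated)
Conditions: LiN(iPr)2, THF, −78 °C; DMF, −78 °C; then H2O
Reagents that add atoms: N,N-dimethylformamide, CN(C)C=O
Why: Directed ortho-metalation with a lithium amide, which does not exchange bromine, removes one of the two equivalent ring protons flanked by Br and OMOM, and the aryllithium is formylated at −78 °C before LiBr can be lost, as is known for MOM-protected 3-bromophenol.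

Step 5
Reactants: 9 1-(3-hydroxy-4-methoxyphenyl)ethanone
Product: 10 1-[4-methoxy-3-(methoxymethoxy)phenyl]ethanone
Conditions: MOMCl, iPr2NEt, CH2Cl2, 0 °C to rt
Reagents that add atoms: chloromethyl methyl ether, COCCl
Why: Phenol O-alkylation under mild amine-base conditions protects the ring B hydroxyl with the same group as ring A, so that one final operation frees all three phenols.

Step 6
Reactants: 10 1-[4-methoxy-3-(methoxymethoxy)phenyl]ethanone; 8 2-bromo-5-geranyl-4,6-bis(methoxymethoxy)benzaldehyde
Product: 12 rac-3-[2-bromo-5-geranyl-4,6-bis(methoxymethoxy)phenyl]-3-hydroxy-1-[4-methoxy-3-(methoxymethoxy)phenyl]propan-1-one, via lithium enolate 11 (not isolated)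
Conditions: LiN(iPr)2, THF, −78 °C; 8, −78 °C; AcOH, −78 °C
Reagents that add atoms: none
Why: Kinetic lithium enolate aldol addition of the methyl ketone to the non-enolisable aldehyde, quenched cold to prevent retro-aldol and dehydration, builds the three-carbon chain; the new carbinol is racemic, which is harmless because it is oxidised in step 11.

Step 7
Reactants: 12 rac-aldol
Product: 13 rac-3-[2-bromo-5-geranyl-4,6-bis(methoxymethoxy)phenyl]-1-[4-methoxy-3-(methoxymethoxy)phenyl]-3-(triisopropylsilyloxy)propan-1-one
Conditions: TIPSOTf, 2,6-lutidine, CH2Cl2, −20 to 0 °C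
Reagents that add atoms: triisopropylsilyl trifluoromethanesulfonate, CC(C)[Si](OS(=O)(=O)C(F)(F)F)(C(C)C)C(C)C
Why: Silylation of a hindered secondary alcohol with a silyl triflate and a hindered pyridine base is fast enough at low temperature to outpace elimination of the aldol and leaves the MOM acetals intact.

Step 8
Reactants: 13 rac-silyloxy ketone
Product: 14 (1S)-3-[2-bromo-5-geranyl-4,6-bis(methoxymethoxy)phenyl]-1-[4-methoxy-3-(methoxymethoxy)phenyl]-3-(triisopropylsilyloxy)propan-1-ol (both C3 epimers)
Conditions: RuCl[(S,S)-TsDPEN](p-cymene) (2 mol%), HCO2H–Et3N (5:2), CH2Cl2, 30 °C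
Reagents that add atoms: none
Why: Noyori–Ikariya asymmetric transfer hydrogenation of the aryl ketone sets the future C2 under catalyst control, the (S,S)-catalyst giving the (S)-aryl carbinol, while aryl bromide, alkenes, acetals and silyl ether are not reduced.

Step 9
Reactants: 14 (1S)-bromo alcohol
Product: 15 (2S)-6-geranyl-4'-methoxy-5,7,3'-tris(methoxymethoxy)-4-(triisopropylsilyloxy)flavan (both C4 epimers)
Conditions: [Pd(allyl)Cl]2 (2.5 mol%), RockPhos (6 mol%), Cs2CO3, toluene, 90 °C
Reagents that add atoms: none
Why: Zerovalent palladium carrying the bulky biarylphosphine inserts into the C8a–Br bond of ring A, Cs2CO3 turns the coordinated C2 hydroxyl into a palladium alkoxide, and C–O reductive elimination forms the O1–C8a bond. The closest known reaction type is the Buchwald intramolecular O-arylation of secondary alcohols with aryl bromides, which gives 2-substituted chromans without loss of configuration. Ring C closes as a six-membered ring by attack of oxygen on the aryl carbon with bromide leaving outside the ring (6-exo-trig in Baldwin terms), through a seven-membered arylpalladium alkoxide. No stereocentre is created and no bond to C2 is broken, so the (S) configuration set in step 8 is carried over unchanged. The step needs reductive elimination to outrun β-hydride elimination at C2–H, which the bulk of RockPhos and the favourable ring size secure, and it needs the C2 alcohol to be the only oxygen able to bind palladium, which the TIPS ether at C4 secures because it does not migrate and blocks retro-aldol cleavage, dehydration and a five-membered palladium chelate.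

Step 10
Reactants: 15 (2S)-4-silyloxyflavan
Product: 16 (2S)-6-geranyl-4'-methoxy-5,7,3'-tris(methoxymethoxy)flavan-4-ol (both C4 epimers)
Conditions: Bu4NF, THF, rt to 40 °C
Reagents that add atoms: none
Why: Fluoride-induced Si–O cleavage frees the C4 alcohol, and at this stage the molecule holds only ethers, acetals and alkenes, none of which is sensitive to basic fluoride.

Step 11
Reactants: 16 (2S)-flavan-4-ol
Product: 17 (2S)-6-geranyl-4'-methoxy-5,7,3'-tris(methoxymethoxy)flavanone
Conditions: Dess–Martin periodinane, NaHCO3, CH2Cl2, 0 °C to rt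
Reagents that add atoms: none
Why: Buffered Dess–Martin oxidation converts both C4 epimers of the benzylic alcohol into the same ketone under near-neutral conditions that touch neither the alkenes nor C2.

Step 12
Reactants: 17 (2S)-tris-MOM flavanone
Product: 18 (2S)-6-geranyl-5,7,3'-trihydroxy-4'-methoxyflavanone (target CNP0264411.1)
Conditions: HCl (1.25 M in MeOH), rt to 40 °C
Reagents that add atoms: none
Why: Acid-catalysed acetal exchange with methanol removes the three aryl MOM groups under the dilute, low-temperature conditions customary for prenylated polyphenols, and C2 should hold because ring opening of a flavanone to the chalcone is a base-driven process.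

**Compound list**

1 | 5-bromoresorcinol | Oc1cc(O)cc(Br)c1 | starting material
2 | 5-bromo-2-iodobenzene-1,3-diol | Oc1cc(Br)cc(O)c1I | intermediate
3 | 5-bromo-2-iodo-1,3-bis(methoxymethoxy)benzene | COCOc1cc(Br)cc(OCOC)c1I | intermediate
4 | geranyl bromide, (2E)-1-bromo-3,7-dimethylocta-2,6-diene | CC(C)=CCC/C(C)=C/CBr | starting material
5 | [4-bromo-2,6-bis(methoxymethoxy)phenyl]magnesium chloride | COCOc1cc(Br)cc(OCOC)c1[Mg]Cl | intermediate
6 | 5-bromo-2-geranyl-1,3-bis(methoxymethoxy)benzene | COCOc1cc(Br)cc(OCOC)c1C/C=C(\C)CCC=C(C)C | intermediate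
7 | [2-bromo-5-geranyl-4,6-bis(methoxymethoxy)phenyl]lithium | [Li]c1c(Br)cc(OCOC)c(C/C=C(\C)CCC=C(C)C)c1OCOC | intermediate
8 | 2-bromo-5-geranyl-4,6-bis(methoxymethoxy)benzaldehyde | O=Cc1c(Br)cc(OCOC)c(C/C=C(\C)CCC=C(C)C)c1OCOC | intermediate
9 | 1-(3-hydroxy-4-methoxyphenyl)ethanone | CC(=O)c1ccc(OC)c(O)c1 | starting material
10 | 1-[4-methoxy-3-(methoxymethoxy)phenyl]ethanone | CC(=O)c1ccc(OC)c(OCOC)c1 | intermediate
11 | lithium 1-[4-methoxy-3-(methoxymethoxy)phenyl]ethenolate | [Li]OC(=C)c1ccc(OC)c(OCOC)c1 | intermediate
12 | rac-3-[2-bromo-5-geranyl-4,6-bis(methoxymethoxy)phenyl]-3-hydroxy-1-[4-methoxy-3-(methoxymethoxy)phenyl]propan-1-one | COc1ccc(C(=O)CC(O)c2c(Br)cc(OCOC)c(C/C=C(\C)CCC=C(C)C)c2OCOC)cc1OCOC | intermediate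
13 | rac-3-[2-bromo-5-geranyl-4,6-bis(methoxymethoxy)phenyl]-1-[4-methoxy-3-(methoxymethoxy)phenyl]-3-(triisopropylsilyloxy)propan-1-one | COc1ccc(C(=O)CC(O[Si](C(C)C)(C(C)C)C(C)C)c2c(Br)cc(OCOC)c(C/C=C(\C)CCC=C(C)C)c2OCOC)cc1OCOC | intermediate
14 | (1S)-3-[2-bromo-5-geranyl-4,6-bis(methoxymethoxy)phenyl]-1-[4-methoxy-3-(methoxymethoxy)phenyl]-3-(triisopropylsilyloxy)propan-1-ol, both C3 epimers | COc1ccc([C@@H](O)CC(O[Si](C(C)C)(C(C)C)C(C)C)c2c(Br)cc(OCOC)c(C/C=C(\C)CCC=C(C)C)c2OCOC)cc1OCOC | intermediate
15 | (2S)-6-geranyl-4'-methoxy-5,7,3'-tris(methoxymethoxy)-4-(triisopropylsilyloxy)flavan, both C4 epimers | COc1ccc([C@@H]2CC(O[Si](C(C)C)(C(C)C)C(C)C)c3c(cc(OCOC)c(C/C=C(\C)CCC=C(C)C)c3OCOC)O2)cc1OCOC | intermediate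
16 | (2S)-6-geranyl-4'-methoxy-5,7,3'-tris(methoxymethoxy)flavan-4-ol, both C4 epimers | COc1ccc([C@@H]2CC(O)c3c(cc(OCOC)c(C/C=C(\C)CCC=C(C)C)c3OCOC)O2)cc1OCOC | intermediate
17 | (2S)-6-geranyl-4'-methoxy-5,7,3'-tris(methoxymethoxy)flavanone | COc1ccc([C@@H]2CC(=O)c3c(cc(OCOC)c(C/C=C(\C)CCC=C(C)C)c3OCOC)O2)cc1OCOC | intermediate
18 | (2S)-6-geranyl-5,7,3'-trihydroxy-4'-methoxyflavanone | COc1ccc([C@@H]2CC(=O)c3c(cc(O)c(C/C=C(\C)CCC=C(C)C)c3O)O2)cc1O | target

**Step count and risks**

Total steps: 12. Longest linear sequence: 11 (steps 1–4 and 6–12, from 5-bromoresorcinol).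

Steps most likely to fail:

1. Step 9 (key step). The palladium alkoxide may undergo β-hydride elimination, oxidising the C2 carbinol and reducing the C–Br bond, or oxidative addition at the ortho-substituted bromide may be slow. The fallback forms the other bond of the same ether (O1–C2) by substitution with inversion. It sets out from 13 and returns at 15. Transfer hydrogenation of 13 with the mirror-image catalyst RuCl[(R,R)-TsDPEN](p-cymene) should give the (1R)-bromo alcohol F1. Miyaura borylation (B2pin2, PdCl2(dppf), KOAc, dioxane, 90 °C) should give the pinacol boronate F2, and oxidation with NaBO3·4H2O in THF–H2O the phenol F3. Mitsunobu cyclisation (PPh3, DIAD, THF, 0 °C) should then close ring C with inversion at the carbinol, giving (2S)-15.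

2. Step 1. Iodination may take place next to bromine or twice. The fallback places geranyl directly. It sets out from 1 and returns at 6, bypassing steps 1–3. Friedel–Crafts allylation of 1 with geraniol (cat. p-TsOH, CHCl3, rt, the reaction type used for cannabigerol) should give 5-bromo-2-geranylresorcinol F4, to be separated from its 4-geranyl isomer by chromatography. MOMCl/iPr2NEt then gives 6.

3. Step 12. Protic acid may add a neighbouring phenol or methanol across a geranyl double bond. The fallback exchanges the protecting group without protic acid and then cleaves with fluoride. It sets out from 17 and returns at 18. TESOTf and 2,2'-bipyridyl in CH2Cl2 (0 °C to rt) should convert the aryl MOM ethers into the tris(triethylsilyl) ether F5. HF·pyridine buffered with pyridine in THF at 0 °C should then free the three phenols.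

**Further compounds**

F1 | step 9 | (1R)-3-[2-bromo-5-geranyl-4,6-bis(methoxymethoxy)phenyl]-1-[4-methoxy-3-(methoxymethoxy)phenyl]-3-(triisopropylsilyloxy)propan-1-ol | COc1ccc([C@H](O)CC(O[Si](C(C)C)(C(C)C)C(C)C)c2c(Br)cc(OCOC)c(C/C=C(\C)CCC=C(C)C)c2OCOC)cc1OCOC
F2 | step 9 | (1R)-3-[5-geranyl-4,6-bis(methoxymethoxy)-2-(4,4,5,5-tetramethyl-1,3,2-dioxaborolan-2-yl)phenyl]-1-[4-methoxy-3-(methoxymethoxy)phenyl]-3-(triisopropylsilyloxy)propan-1-ol | COc1ccc([C@H](O)CC(O[Si](C(C)C)(C(C)C)C(C)C)c2c(B3OC(C)(C)C(C)(C)O3)cc(OCOC)c(C/C=C(\C)CCC=C(C)C)c2OCOC)cc1OCOC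
F3 | step 9 | (1R)-3-[5-geranyl-2-hydroxy-4,6-bis(methoxymethoxy)phenyl]-1-[4-methoxy-3-(methoxymethoxy)phenyl]-3-(triisopropylsilyloxy)propan-1-ol | COc1ccc([C@H](O)CC(O[Si](C(C)C)(C(C)C)C(C)C)c2c(O)cc(OCOC)c(C/C=C(\C)CCC=C(C)C)c2OCOC)cc1OCOC
F4 | step 1 | 5-bromo-2-geranylresorcinol | Oc1cc(Br)cc(O)c1C/C=C(\C)CCC=C(C)C
F5 | step 12 | (2S)-6-geranyl-4'-methoxy-5,7,3'-tris(triethylsilyloxy)flavanone | COc1ccc([C@@H]2CC(=O)c3c(cc(O[Si](CC)(CC)CC)c(C/C=C(\C)CCC=C(C)C)c3O[Si](CC)(CC)CC)O2)cc1O[Si](CC)(CC)CC
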